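The south-west run has the flask's charge of starting material with half its protic impurity, so I reckon the flask from that run's rates.

| flask | starting material | protic impurity | remark | time |
|---|---|---|---|---|
| south-east | 0.19 M (fed, over 3.0 min) | 0.0145 M | run made earlier |  |
| south | 0.43 M (fed, over 3.0 min) | 0.0145 M | run made earlier |  |
| south-west | 0.29 M (fed, over 3.0 min) | 0.0073 M | run made earlier |  |
| flask | 0.29 M (fed, over 3.0 min) | 0.0145 M |  | 1.5 h |

| run | time / min | target / % | starting material / % |
|---|---|---|---|
| south-east | 2.50 | 16.0 | 63.8 |
| south-east | 5.00 | 46.9 | 42.3 |
| south-east | 12.0 | 57.9 | 21.4 |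
| south-east | 25.0 | 48.3 | 14.7 |
| south-east | 50.0 | 33.9 | 10.4 |
| south | 2.50 | 29.2 | 52.0 |
| south | 5.00 | 61.1 | 25.4 |
| south | 12.0 | 62.3 | 10.4 |
| south | 25.0 | 46.0 | 9.2 |
| south | 50.0 | 29.5 | 7.0 |
| south-west | 2.50 | 22.2 | 57.2 |
| south-west | 5.00 | 57.4 | 34.8 |
| south-west | 12.0 | 60.9 | 17.0 |
| south-west | 25.0 | 48.3 | 13.1 |
| south-west | 50.0 | 32.1 | 8.4 |

(readings scatter by 1 percentage point)

- percent here means starting material units held: one target or over-reaction product counts as two
- percent here means starting material units held: one side product counts as three
- the analysis behind the earlier runs scatters by 1 percentage point, standard deviation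
- steps thought possible: starting material + protic impurity -> quenched substrate; 2 starting material <-> target; starting material + target -> side product; target -> over-reaction product
- percentages count the whole charge, also what has not yet gone in

1. when, up to 1.5 h, the flask holds most target
2. the amount of target, in percent of the starting material charged, at that time

1. In the south-west run, target changes at 0.141 min⁻¹ of the charge between 2.50 min and 5.00 min, and at −0.00969 min⁻¹ between 12.0 min and 25.0 min.

2. I write this net rate as gain minus loss: gain is a constant times starting material squared, and loss is D times target. Interval means give the gain constant as 0.758 min⁻¹ and D as 0.0492 min⁻¹. D is the loss constant, a pseudo-first-order reading: the fraction of target leaving per minute by whatever route.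

3. Between 5.00 min and 12.0 min, gain slows by a factor 4.19, from 0.0918 min⁻¹ to 0.0219 min⁻¹. Loss at the 12.0 min target reading is 0.0300 min⁻¹, so the lines cross at 10.5 min.

4. Going round again, the flask quenches 2.48% more of its charge. Taking that off target gives 58.4%, and the crossing moves to 0.178 h. That is my reckoning for the flask.

5. The forecast gives 0.145 h (0.115 h to 0.185 h) and 61.5% (59.5% to 64%), because “net growth reaches zero near 8–9 min”.

The flask peaks at 0.150 h with 61.1%, which is 1.68 min before my crossing and 2.7 percentage points above my target.

    starting material + protic impurity → quenched substrate (k = 0.0774 L mol⁻¹ s⁻¹)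
    2 starting material ⇌ target (K = 65.0 L mol⁻¹, k = 0.0190 L mol⁻¹ s⁻¹)
    starting material + target → side product (k = 0.00383 L mol⁻¹ s⁻¹)
    target → over-reaction product (k = 1.56 × 10⁻⁴ s⁻¹)

Half the net turnover of starting material into target is done by 0.0524 h, around the end of the feed, when starting material stands at 61.3%. Half the turnover to side product comes at 0.328 h, after the peak. At the flask's peak, gain is 0.0278 min⁻¹ and D gives a loss of 0.0301 min⁻¹.

For the neighbour left until 25 min, the south-west readings at that time give a loss of 0.0238 min⁻¹ against a gain of 0.0130 min⁻¹, so target should be falling. That neighbour holds 48.7%, down from its highest 61.1%.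

The readings were computed from invented constants.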